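**Plan**

- Retrosynthesis: the two acetates come off first, then the C13–C14 vinyl bond (Stille) and the C12=C13 alkene (iodo-Wittig on a C12 aldehyde made from an allyl group), then the C8–O bond (enol ether oxidation), the C9–C11 bond (allyl Grignard on a C9 ketone), and last the C1–C10 and C4–C5 bonds of ring A (Diels–Alder).
- Enabling feature: ring B (C5–C10) has oxygen at C6, methyls at C8 and C10 and a carbon branch at C9, which is 2,6-dimethyl-1,4-benzoquinone with its carbonyls at C6 and C9; ring A (C1–C4) is a four-carbon diene whose terminus C4 carries the gem-dimethyl group.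
- Forward: ring B is the quinone and ring A closes onto its C5=C10 bond in step 1; the C9 ketone then takes the side-chain carbons, its oxygen is transposed to C7, C8 is hydroxylated, and the (12Z)-diene is built last.
- Stereochemistry: C10 from the chiral boron catalyst; C5 by equilibration to the trans-decalin; C9 by axial protonation in the dissolving-metal reduction; C8 by epoxidation anti to the C10 methyl; C6 by equilibration to the equatorial ether; C7 by axial hydride delivery; 12Z from the iodo-ylide olefination, retained in the cross-coupling.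

Key step: step 1

Convention: labdane numbering (C1–C20) is used for every bicyclic compound; syn and anti give the face of a substituent relative to the C10 methyl group (C20). The target is ent-(12Z)-6α,7β-diacetoxylabda-12,14-dien-8α-ol, (5R,6S,7R,8R,9S,10R).

Assumption: the sense of induction in step 1 follows the usual pre-transition-state model of this catalyst family, by which the (S)-prolinol-derived catalyst is expected to give the (4aS,8aR) adduct; were the opposite sense found, the (R)-catalyst would be used with no other change.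

**Route**

Step 1
Reactants: 1 2,6-dimethyl-1,4-benzoquinone; 2 4-methylpenta-1,3-diene
Product: 3 cis-fused adduct (4aS,8aR)-2,5,5,8a-tetramethyl-4a,5,8,8a-tetrahydronaphthalene-1,4-dione (ketones at C6 and C9; alkenes C2=C3 and C7=C8; C5–H syn)
Conditions: (S)-3,3-diphenyl-1-(2-methylphenyl)tetrahydro-1H,3H-pyrrolo[1,2-c][1,3,2]oxazaborole (24 mol %), HNTf2 (20 mol %), 2 (5 equiv), CH2Cl2, −20 → 0 °C
Reagents that add atoms: none
Why: Catalytic enantioselective Diels–Alder reaction of a quinone: the boron cation binds the lone pair of the C6 carbonyl that is syn to C5–H (a C–H···O contact to the ring oxygen fixes the geometry), which makes C10 the β-carbon, and the CH2 terminus of 2 (largest HOMO coefficient) bonds to C10 slightly ahead of the C4–C5 bond in a concerted, asynchronous [4+2] addition. The closest known reaction type is the oxazaborolidinium-catalysed cycloaddition of alkyl-substituted 1,4-benzoquinones with 2-silyloxy- and alkyl-1,3-dienes. Ring A closes as a six-membered ring by suprafacial–suprafacial [4+2] cycloaddition across C5=C10. C10 is set by the catalyst, whose phenyl group next to the bound dienophile covers one face of C5=C10 so that the diene adds to the open face, and C5 follows from suprafacial addition (H and CH3 cis). The step needs regio-, site- and face selectivity: the first comes from coordination at the unhindered C6 carbonyl (the C9 carbonyl lies between two methyl-bearing carbons and offers no α-C–H contact) reinforced by the polarisation of the diene, the second is no issue because the two methylated double bonds of 1 are equivalent by symmetry, and the third is the catalyst's. Because the cis-methyl at the C4 terminus disfavours the s-cis conformer, the diene is used in excess at a higher temperature than usual, and the oxazaborolidine is kept in slight excess over HNTf2 so that no free acid isomerises or oligomerises the diene.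

Step 2
Reactants: 3 cis-fused adduct
Product: 4 trans-fused enedione (4aR,8aR)-2,5,5,8a-tetramethyl-4a,5,8,8a-tetrahydronaphthalene-1,4-dione (C5–H anti)
Conditions: DBU (0.3 equiv), CH2Cl2, rt
Reagents that add atoms: none
Why: Thermodynamic epimerisation by reversible enolisation of the C6 ketone towards C5 (base-mediated equilibration, as used for cis-fused quinone adducts): reprotonation should give the trans-decalin, which frees the C4 gem-dimethyl group from the concave face of the cis bicycle, while the quaternary C10 cannot change.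

Step 3
Reactants: 4 trans-fused enedione
Product: 5 trans-fused 6-hydroxy-2,7-dien-9-one (C6–OH syn)
Conditions: NaBH4, CeCl3·7H2O, MeOH, −78 °C
Reagents that add atoms: none
Why: Luche reduction: the cerium-assisted hydride adds 1,2 to the C6 carbonyl, which is flanked by two CH groups, and not to the C9 carbonyl between the quaternary C10 and the methyl-bearing C8; hydride arrives anti to the C10 and axial C4 methyls, so C6–OH is expected syn, a centre that step 8 equilibrates.

Step 4
Reactants: 5 6-hydroxy-2,7-dien-9-one
Product: 6 6-syn-triethylsilyloxy-2,7-dien-9-one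
Conditions: Et3SiOTf, 2,6-lutidine, CH2Cl2, −78 → 0 °C
Reagents that add atoms: triethylsilyl trifluoromethanesulfonate, CC[Si](CC)(CC)OS(=O)(=O)C(F)(F)F
Why: Silyl ether formation with a silyl triflate and a hindered pyridine base, the standard answer to a hydroxyl flanked by two syn-axial methyl groups; the small triethylsilyl group is chosen for that reason and because fluoride removes it at the end before any ester is present.

Step 5
Reactants: 6 6-syn-triethylsilyloxy-2,7-dien-9-one
Product: 7 6-syn-triethylsilyloxy-7-en-9-one (ring A saturated)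
Conditions: H2 (1 atm), RhCl(PPh3)3 (10 mol %), toluene, rt
Reagents that add atoms: none
Why: Homogeneous hydrogenation with RhCl(PPh3)3, which reduces the cis-disubstituted C2=C3 alkene far faster than the trisubstituted, conjugated C7=C8 alkene that is further shielded by the neighbouring silyloxy group (the selectivity known from carvone).

Step 6
Reactants: 7 6-syn-triethylsilyloxy-7-en-9-one
Product: 8 9-allyl-9-hydroxy-6-syn-triethylsilyloxy-7-ene (allyl anti; OH syn)
Conditions: CH2=CHCH2MgBr (3 equiv), THF, −78 → 0 °C; aq NH4Cl
Reagents that add atoms: allylmagnesium bromide, C=CC[Mg]Br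
Why: Grignard 1,2-addition: allylmagnesium bromide adds to hindered, non-enolisable enone carbonyls through a six-membered transition state without conjugate addition; attack anti to the C10 methyl is expected, but the C9 centre is erased in step 7.

Step 7
Reactants: 8 9-allyl-9-hydroxy-6-syn-triethylsilyloxy-7-ene
Product: 9 9-allyl-6-syn-triethylsilyloxy-8-en-7-one
Conditions: pyridinium chlorochromate C5H5NH[CrO3Cl] (3 equiv), 4 Å molecular sieves, CH2Cl2, rt
Reagents that add atoms: pyridinium chlorochromate, [O-][Cr](=O)(=O)Cl.c1cc[nH+]cc1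
Why: Dauben–Babler oxidative transposition: the chromate ester of the tertiary allylic alcohol undergoes a [3,3] shift that carries oxygen to C7 and moves the alkene to C8=C9, and hexavalent chromium then oxidises the secondary C7 chromate to the enone; the silyl ether and the terminal alkene are inert.

Step 8
Reactants: 9 9-allyl-6-syn-triethylsilyloxy-8-en-7-one
Product: 10 9-allyl-6-anti-triethylsilyloxy-8-en-7-one
Conditions: DBU (2 equiv), toluene, 80 °C
Reagents that add atoms: none
Why: Base-mediated equilibration through the cross-conjugated C6 dienolate: the silyloxy group should leave the syn face, where it is 1,3-diaxial to both the C10 and the axial C4 methyl, for the anti (equatorial) position that the target requires, and any γ-deprotonation returns to the conjugated tetrasubstituted enone.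

Step 9
Reactants: 10 9-allyl-6-anti-triethylsilyloxy-8-en-7-one
Product: 12 9-allyl-6-anti,7-bis(triethylsilyloxy)-7-ene (C9–H anti), via lithium enolate 11 (not isolated)
Conditions: Li (2.5 equiv), t-BuOH (1.0 equiv), NH3/THF, −78 °C; isoprene; NH3 removed; Et3SiCl, Et3N, THF, −78 → 0 °C
Reagents that add atoms: chlorotriethylsilane, CC[Si](CC)(CC)Cl
Why: Stork reductive silylation: two-electron reduction of the enone with one equivalent of t-BuOH protonates C9 axially, anti to the C10 methyl (allyl equatorial, syn), and leaves the regiodefined C7=C8 lithium enolate, which Et3SiCl traps on oxygen; the equatorial C6–O bond is orthogonal to the enone π system and should not be expelled, and the isolated alkene is not reduced.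

Step 10
Reactants: 12 9-allyl-6-anti,7-bis(triethylsilyloxy)-7-ene
Product: 14 9-allyl-6-anti,8-anti-bis(triethylsilyloxy)-7-one (C8 methyl syn), via silyloxy epoxide 13 (not isolated)
Conditions: mCPBA (1.05 equiv), NaHCO3, CH2Cl2, −20 °C
Reagents that add atoms: 3-chloroperbenzoic acid, O=C(OO)c1cccc(Cl)c1
Why: Rubottom oxidation: the peracid epoxidises the electron-rich tetrasubstituted enol ether (much faster than the terminal alkene) on the face anti to the axial C10 methyl, and the silyloxy epoxide opens with 1,4-silyl migration to the α-silyloxy ketone, which places the C8 oxygen anti and the C8 methyl syn (axial).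

Step 11
Reactants: 14 9-allyl-6-anti,8-anti-bis(triethylsilyloxy)-7-one
Product: 16 6-anti,8-anti-bis(triethylsilyloxy)-7-oxo C12 aldehyde (C9–CH2–CHO), via ozonide 15 (not isolated)
Conditions: O3, CH2Cl2, −78 °C; PPh3, −78 °C → rt
Reagents that add atoms: ozone, [O-][O+]=O
Why: Ozonolysis with reductive work-up cleaves the only alkene to the C12 aldehyde; with the C8 oxygen silylated the γ-hydroxy aldehyde cannot close to a lactol.

Step 12
Reactants: 16 C12 aldehyde
Product: 17 (12Z)-13-iodo-12-ene (side chain CH2–CH=C(I)CH3 with iodine cis to C11; 6-anti,8-anti-bis(triethylsilyloxy)-7-one)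
Conditions: [Ph3PCH2CH3]I, n-BuLi, THF, 0 °C → rt; I2, −78 °C; NaN(SiMe3)2, −20 °C; then 16, −78 °C
Reagents that add atoms: ethyltriphenylphosphonium iodide, CC[P+](c1ccccc1)(c1ccccc1)c1ccccc1.[I-]; iodine, [I][I]
Why: Stork–Zhao-type Wittig olefination with the α-iodoethylidene ylide (Zhao–Smith variant), which under kinetic control at −78 °C gives the (Z)-2-iodoalkene with iodine cis to C11; the aldehyde reacts while the hindered, doubly α-oxygenated C7 ketone does not.

Step 13
Reactants: 17 (12Z)-13-iodo-12-ene
Product: 18 (12Z)-6-anti,8-anti-bis(triethylsilyloxy)-12,14-dien-7-one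
Conditions: CH2=CHSnBu3, Pd2(dba)3 (5 mol %), AsPh3 (20 mol %), CuI (10 mol %), NMP, rt → 40 °C
Reagents that add atoms: tributyl(vinyl)stannane, C=C[Sn](CCCC)(CCCC)CCCC
Why: Stille cross-coupling: oxidative addition of the alkenyl iodide to zerovalent palladium, transmetalation from tin and reductive elimination all proceed with retention, so the vinyl group ends cis to C11 and the (12Z)-diene forms under neutral conditions.

Step 14
Reactants: 18 (12Z)-6-anti,8-anti-bis(triethylsilyloxy)-12,14-dien-7-one
Product: 19 (12Z)-6-anti,8-anti-bis(triethylsilyloxy)-12,14-dien-7-syn-ol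
Conditions: NaBH4, MeOH/THF, −20 → 0 °C
Reagents that add atoms: none
Why: Borohydride reduction of a cyclohexanone: the small hydride should enter axially on the face anti to the C10 methyl, away from the axial C8 methyl, to give the equatorial C7–OH (syn); the diene is inert, and any silyl migration between the neighbouring oxygens is without consequence because step 15 removes all silyl groups.

Step 15
Reactants: 19 (12Z)-6-anti,8-anti-bis(triethylsilyloxy)-12,14-dien-7-syn-ol
Product: 20 (12Z)-12,14-diene-6-anti,7-syn,8-anti-triol
Conditions: Bu4NF (5 equiv), THF, rt → 45 °C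
Reagents that add atoms: none
Why: Fluoride-mediated desilylation cleaves both triethylsilyl ethers under basic conditions, which spare the acid-labile hydroxy diene (acid would close an ether from C8–OH onto the diene) and meet no ester that could migrate.

Step 16
Reactants: 20 (12Z)-12,14-diene-6-anti,7-syn,8-anti-triol
Product: 21 ent-(12Z)-6α,7β-diacetoxylabda-12,14-dien-8α-ol (target)
Conditions: Ac2O, pyridine, DMAP (0.2 equiv), CH2Cl2, 0 °C → rt
Reagents that add atoms: acetic anhydride, CC(=O)OC(C)=O
Why: Nucleophile-catalysed acetylation (DMAP): the two secondary, equatorial hydroxyls at C6 and C7 are acylated while the tertiary C8–OH stays free, which completes 21.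

**Compound list**

1 | 2,6-dimethyl-1,4-benzoquinone | CC1=CC(=O)C=C(C)C1=O | starting material
2 | 4-methylpenta-1,3-diene | C=CC=C(C)C | starting material
3 | cis-fused adduct (4aS,8aR)-2,5,5,8a-tetramethyl-4a,5,8,8a-tetrahydronaphthalene-1,4-dione | O=C1C(C)=CC(=O)[C@H]2C(C)(C)C=CC[C@]21C | intermediate
4 | trans-fused enedione (4aR,8aR)-2,5,5,8a-tetramethyl-4a,5,8,8a-tetrahydronaphthalene-1,4-dione | O=C1C(C)=CC(=O)[C@@H]2C(C)(C)C=CC[C@]21C | intermediate
5 | trans-fused 6-hydroxy-2,7-dien-9-one (C6–OH syn) | O=C1C(C)=C[C@H](O)[C@@H]2C(C)(C)C=CC[C@]21C | intermediate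
6 | 6-syn-triethylsilyloxy-2,7-dien-9-one | O=C1C(C)=C[C@H](O[Si](CC)(CC)CC)[C@@H]2C(C)(C)C=CC[C@]21C | intermediate
7 | 6-syn-triethylsilyloxy-7-en-9-one | O=C1C(C)=C[C@H](O[Si](CC)(CC)CC)[C@@H]2C(C)(C)CCC[C@]21C | intermediate
8 | 9-allyl-9-hydroxy-6-syn-triethylsilyloxy-7-ene (allyl anti; OH syn) | C=CC[C@@]1(O)C(C)=C[C@H](O[Si](CC)(CC)CC)[C@@H]2C(C)(C)CCC[C@]21C | intermediate
9 | 9-allyl-6-syn-triethylsilyloxy-8-en-7-one | C=CCC1=C(C)C(=O)[C@H](O[Si](CC)(CC)CC)[C@@H]2C(C)(C)CCC[C@]21C | intermediate
10 | 9-allyl-6-anti-triethylsilyloxy-8-en-7-one | C=CCC1=C(C)C(=O)[C@@H](O[Si](CC)(CC)CC)[C@@H]2C(C)(C)CCC[C@]21C | intermediate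
11 | lithium enolate (C7–OLi, C7=C8; C9–H anti) | C=CC[C@@H]1C(C)=C([O-])[C@@H](O[Si](CC)(CC)CC)[C@@H]2C(C)(C)CCC[C@]21C.[Li+] | intermediate (not isolated)
12 | 9-allyl-6-anti,7-bis(triethylsilyloxy)-7-ene | C=CC[C@@H]1C(C)=C(O[Si](CC)(CC)CC)[C@@H](O[Si](CC)(CC)CC)[C@@H]2C(C)(C)CCC[C@]21C | intermediate
13 | silyloxy epoxide (7,8-epoxide, oxygen anti) | C=CC[C@@H]1[C@@]2(C)O[C@@]2(O[Si](CC)(CC)CC)[C@@H](O[Si](CC)(CC)CC)[C@@H]3C(C)(C)CCC[C@]31C | intermediate (not isolated)
14 | 9-allyl-6-anti,8-anti-bis(triethylsilyloxy)-7-one | C=CC[C@@H]1[C@@](C)(O[Si](CC)(CC)CC)C(=O)[C@@H](O[Si](CC)(CC)CC)[C@@H]2C(C)(C)CCC[C@]21C | intermediate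
15 | ozonide (1,2,4-trioxolane of the allyl group) | O1OCOC1C[C@@H]3[C@@](C)(O[Si](CC)(CC)CC)C(=O)[C@@H](O[Si](CC)(CC)CC)[C@@H]4C(C)(C)CCC[C@]43C | intermediate (not isolated)
16 | 6-anti,8-anti-bis(triethylsilyloxy)-7-oxo C12 aldehyde | O=CC[C@@H]1[C@@](C)(O[Si](CC)(CC)CC)C(=O)[C@@H](O[Si](CC)(CC)CC)[C@@H]2C(C)(C)CCC[C@]21C | intermediate
17 | (12Z)-13-iodo-12-ene | I/C(C)=C\C[C@@H]1[C@@](C)(O[Si](CC)(CC)CC)C(=O)[C@@H](O[Si](CC)(CC)CC)[C@@H]2C(C)(C)CCC[C@]21C | intermediate
18 | (12Z)-6-anti,8-anti-bis(triethylsilyloxy)-12,14-dien-7-one | C=C/C(C)=C\C[C@@H]1[C@@](C)(O[Si](CC)(CC)CC)C(=O)[C@@H](O[Si](CC)(CC)CC)[C@@H]2C(C)(C)CCC[C@]21C | intermediate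
19 | (12Z)-6-anti,8-anti-bis(triethylsilyloxy)-12,14-dien-7-syn-ol | C=C/C(C)=C\C[C@@H]1[C@@](C)(O[Si](CC)(CC)CC)[C@H](O)[C@@H](O[Si](CC)(CC)CC)[C@@H]2C(C)(C)CCC[C@]21C | intermediate
20 | (12Z)-12,14-diene-6-anti,7-syn,8-anti-triol | C=C/C(C)=C\C[C@@H]1[C@@](C)(O)[C@H](O)[C@@H](O)[C@@H]2C(C)(C)CCC[C@]21C | intermediate
21 | ent-(12Z)-6α,7β-diacetoxylabda-12,14-dien-8α-ol | C=C/C(C)=C\C[C@@H]1[C@@](C)(O)[C@H](OC(C)=O)[C@@H](OC(C)=O)[C@@H]2C(C)(C)CCC[C@]21C | target

**Count and risks**

Total steps: 16. Longest linear sequence: 16 steps (1 and 2 are both commercial and meet in step 1).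

Steps most likely to fail:

Step 1. The cycloaddition may stall, because the cis-methyl of the diene terminus disfavours the reactive s-cis conformer. The acid-sensitive diene may also isomerise to 2-methylpenta-1,3-diene and oligomerise faster than it adds. The fallback sets out from 1 and replaces the hydrocarbon diene by 4-methyl-2-(triisopropylsilyloxy)penta-1,3-diene F1, made from mesityl oxide with LiN(i-Pr)2 and i-Pr3SiOTf in THF at −78 °C. 2-Silyloxydienes are the standard partners of quinones under the same catalyst. The nucleophilic CH2 terminus of F1 again bonds to C10, and a stepwise Mukaiyama–Michael addition and ring closure is open to it, so the first bond does not require the strained s-cis geometry. The product, the cis-fused adduct bearing a C2 silyl enol ether F2, would be converted into the C2 enol triflate F3 with Bu4N[Ph3SiF2] and N-(5-chloropyridin-2-yl)bis(trifluoromethanesulfonimide) in THF; the hindered C5–H should be slow to quench the enolate. F3 would then be reduced with Pd(OAc)2, PPh3, Bu3N and HCO2H in DMF to the C2=C3 alkene, which is compound 3, where the route is rejoined.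

Step 9. Electron transfer to the enone may expel the neighbouring C6 silyloxy group (reductive cleavage next to the carbonyl) or over-reduce the ketone. The fallback sets out from 10 and cleaves the silyl ether with HF·pyridine in THF to the 6-anti-hydroxy enone F4. In Li/NH3 the hydroxyl proton of F4 is the single proton source for C9 and the resulting alkoxide is no leaving group, so the dilithium alkoxide enolate F5 should form. Excess Et3SiCl with Et3N silylates both oxygens and gives 12, where the route is rejoined.

Step 12. The thermally fragile iodo-ylide may decompose before it reacts with the β-branched aldehyde, or the olefination may give poor Z selectivity. The fallback sets out from 16: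
- Still–Gennari olefination (methyl 2-[bis(2,2,2-trifluoroethoxy)phosphoryl]propanoate, KN(SiMe3)2, 18-crown-6, THF, −78 °C) would give the methyl (Z)-2-methylenoate F6.
- NaBH4 reduces the C7 ketone as in step 14 to the 7-syn-hydroxy ester F7.
- i-Bu2AlH in CH2Cl2 at −78 °C gives the (Z)-allylic alcohol F8.
- MnO2 oxidises only the allylic alcohol to the (Z)-enal F9, which is used at once to avoid isomerisation.
- Methylenation with Ph3P=CH2 in THF gives 19, where the route is rejoined.

Further compounds
F1 | step 1 | 4-methyl-2-(triisopropylsilyloxy)penta-1,3-diene | C=C(O[Si](C(C)C)(C(C)C)C(C)C)C=C(C)C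
F2 | step 1 | cis-fused adduct bearing a C2 silyl enol ether | O=C1C(C)=CC(=O)[C@H]2C(C)(C)C=C(O[Si](C(C)C)(C(C)C)C(C)C)C[C@]21C
F3 | step 1 | C2 enol triflate of the cis-fused adduct | O=C1C(C)=CC(=O)[C@H]2C(C)(C)C=C(OS(=O)(=O)C(F)(F)F)C[C@]21C
F4 | step 9 | 9-allyl-6-anti-hydroxy-8-en-7-one | C=CCC1=C(C)C(=O)[C@@H](O)[C@@H]2C(C)(C)CCC[C@]21C
F5 | step 9 | dilithium alkoxide enolate | C=CC[C@@H]1C(C)=C([O-])[C@@H]([O-])[C@@H]2C(C)(C)CCC[C@]21C.[Li+].[Li+]
F6 | step 12 | methyl (Z)-2-methylenoate (7-ketone) | COC(=O)/C(C)=C\C[C@@H]1[C@@](C)(O[Si](CC)(CC)CC)C(=O)[C@@H](O[Si](CC)(CC)CC)[C@@H]2C(C)(C)CCC[C@]21C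
F7 | step 12 | methyl (Z)-2-methylenoate (7-syn-ol) | COC(=O)/C(C)=C\C[C@@H]1[C@@](C)(O[Si](CC)(CC)CC)[C@H](O)[C@@H](O[Si](CC)(CC)CC)[C@@H]2C(C)(C)CCC[C@]21C
F8 | step 12 | (Z)-allylic alcohol | OC/C(C)=C\C[C@@H]1[C@@](C)(O[Si](CC)(CC)CC)[C@H](O)[C@@H](O[Si](CC)(CC)CC)[C@@H]2C(C)(C)CCC[C@]21C
F9 | step 12 | (Z)-enal | O=C/C(C)=C\C[C@@H]1[C@@](C)(O[Si](CC)(CC)CC)[C@H](O)[C@@H](O[Si](CC)(CC)CC)[C@@H]2C(C)(C)CCC[C@]21C
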